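The ratio I carry is r: Z found, over the J lost and not found as Z, a selectivity factor. The last readings give r = 0.914 in cedar at 50 °C and 0.668 in ash at 78 °C.

| flask | J | G | temperature | remark | time |
|---|---|---|---|---|---|
| cedar | 0.050 M | 0.030 M | 50 °C | run made earlier |  |
| ash | 0.050 M | 0.12 M | 78 °C | run made earlier |  |
| maple | 0.025 M | 0.060 M | 50 °C | run made earlier |  |
| south | 0.050 M | 0.0600 M | 85 °C |  | 8.0 d |
| north-west | 0.050 M | 0.0600 M | 100 °C |  | 8.0 d |
| south-west | 0.050 M | 0.0600 M | 55 °C |  | 8.0 d |
| north | 0.050 M | 0.0600 M | 70 °C |  | 8.0 d |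

- cedar (time / d: Z / %, J / %): 5.00: 3.1, 95.1; 8.00: 4.3, 93.6; 10.0: 3.6, 89.6; 15.0: 6.6, 84.8; 25.0: 11.6, 75.5; 30.0: 11.8, 71.2; 60.0: 22.4, 53.1
- ash (time / d: Z / %, J / %): 0.833: 2.6, 94.3; 1.25: 2.9, 92.4; 1.67: 4.6, 87.2; 2.50: 7.5, 82.2; 4.00: 11.1, 68.8; 6.00: 17.3, 55.7; 10.0: 25.2, 37.1
- maple (time / d: Z / %, J / %): 5.00: 0.7, 93.2; 15.0: 7.9, 85.1; 25.0: 12.3, 75.0; 30.0: 12.6, 74.0; 60.0: 24.4, 50.9

(each reading ± 1 percentage point)

- G is a solid; its amount is given per volume of the solution
- candidate steps: E + Z -> X + Q; G <-> E; E + L -> X + Q; J + E -> L + Q; J + E -> Z + Q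
- at the start none of G is in solution

- the flask with the highest amount of Z, in percent of the J charged ("all alike" if they lie within 1.5 percentage points) (south / north-west / south-west / north / all alike)
- final Z, as a percentage of the J charged, in south
- final Z, as a percentage of the J charged, in north-west
- final Z, as a percentage of the J charged, in south-west
- final Z, as a percentage of the J charged, in north

Cedar and maple differ in G and in starting J. Yet 53.1% and 50.9% of J stand at 60.0 d. So I treat the loss as pseudo-first-order in J, with constant k. The last readings give: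

k = 0.0105 d⁻¹ in cedar, 0.0992 d⁻¹ in ash

Their Arrhenius slope is 9080 K. So for north-west:

k = 0.455 d⁻¹, J left after 8.0 d = 2.62%

The charge holds 1.20 equivalents of G per J, so I let the loss run on.

Now I join the ends. Early, Z is the share s = r/(1 + r) of the J lost. Late, in north-west, the J lost approaches the whole charge. So I write Z = s(1 − e^(−kt)) and assume that Z survives. With the ash r this gives 39.0%.

The weak link is that r was held at the ash value. So I give r its own slope, 1270 K:

r = 0.540 at 100 °C, Z = 34.2%

This branching ratio at the flask's temperature, Z made per J sent elsewhere, is what I carry. The same reckoning gives south 28.1% and north 14.8%. South-west is colder still. So I commit to north-west, higher than south.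

The forecast names south, with 27% there, 24% in north-west, 6% in south-west and 16% in north. For north-west it says G runs out, “which halts further loss of Z near 24%”. That number is what the last ash reading gives, taken over. My 34.2% differs from it.

The simulation gives north-west: 33.7% there, 27.8% in south, 5.77% in south-west, 15.0% in north.

    E + Z → X + Q (k = 0.00840 M⁻¹ h⁻¹, Ea = 117 kJ mol⁻¹)
    G ⇌ E, rate k2*(cs2 - [E]) while solid is left; crystals form when [E] > cs2 (solubility = 12.0 mM, k = 0.150 h⁻¹)
    E + L → X + Q (k = 0.0190 M⁻¹ h⁻¹, Ea = 80.0 kJ mol⁻¹)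
    J + E → L + Q (k = 1.20 M⁻¹ h⁻¹, Ea = 82.0 kJ mol⁻¹)
    J + E → Z + Q (k = 0.650 M⁻¹ h⁻¹, Ea = 71.0 kJ mol⁻¹)
    (constants at 100 °C)

In north-west, J left at 3.1% and Z at 33.7% make r = 0.533, and the constant of the path from J + E to Z + Q stands to that of the path to L + Q as 0.542 at 100 °C. A neighbour of north-west at the same temperature, charged with 0.036 M of G, holds at 8.00 d 28.7% of J and 0.40% of its G, solid or dissolved. My ratio gives it 25.0% of Z, and it holds 25.0%.

Readings and results are calculated for an exercise.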